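## Structural features

The target 23 is a 2(5H)-furanone with the ring O1–C2(=O)–C3=C4–C5. C3 carries a methyl group, C4 a carboxyl group (C6), and C5 an unbranched saturated chain C1′–C15′ whose last carbon is a second carboxyl group. C5 is the only stereocentre and is R; it lies between the ring oxygen and the fully substituted C3=C4 bond, with no neighbouring centre to relay from. The C5–H bond is allylic, α to oxygen and vinylogously activated by both carbonyl groups, so its removal would give an aromatic 2-oxidofuran; C5 is therefore the fragile point under base. The C3=C4 alkene is tetrasubstituted and conjugated to C2 and C6, which makes it the thermodynamic sink of the exocyclic C3=CH2 isomer. The two carboxylic acids and the long chain are otherwise undemanding. The real difficulty is to place three different carbon substituents on the contiguous atoms C3, C4 and C5 and still have C5 as one enantiomer once the alkene is in place. The key step uses the fact that C4 carries both C6 and the C3–C2 acyl unit: C6 and C2 stand in a 1,4-relationship through C4–C3, which is what is left when a cyclopropane C3–C4–C6 with an oxygen donor on C6 and the C2 ester on C3 is cleaved between C3 and C6, and the C5 oxygen is then positioned to close the lactone ring on C2.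

## Logic of the disconnections

23 ⇒ 20. No skeletal bond is cut; the C3=C4 π bond is moved to the exocyclic position C3=CH2. The endocyclic alkene is the stable isomer, so it can be made last by a prototropic shift. The gain is that C4 becomes an sp3 carbon of a saturated lactone and the retron of an α-methylenation appears. The forward step must remove C4–H and leave C5–H alone.

20 ⇒ 17. The exocyclic C3=CH2 bond is cut, taking the future methyl carbon back to a one-carbon electrophile. C3 is the only enolisable lactone position, so the carbon can be put on late. This leaves a plain trans-4,5-disubstituted lactone diacid. The forward step must functionalise C3 in the presence of two free acids.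

17 ⇒ 16 ⇒ 15 + 4. The C2′–C3′ bond is cut, as an alkene made by cross-metathesis. This splits the molecule into a small chiral lactone with a three-carbon stub and an achiral chain piece, so all stereochemistry sits in 15. The benzyl ester in 4 keeps the partner and its homodimer neutral, so the acidic cross product can be extracted, and it is removed by the hydrogenation that the chain needs anyway. The forward step must favour cross- over homo-coupling and tolerate a free acid.

4 ⇒ 3 ⇒ 1 + 2. The C4′–C5′ bond is cut. The ω-bromo acid 1 is a commodity and 2 supplies the terminal alkene. The coupling must take place at the primary bromide while the carboxylate is present.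

15 ⇒ 14. Only the oxidation level of C6 is changed. The aldehyde is what the ring-opening step delivers; oxidising it at once removes the epimerisable, eliminable β-acyloxy aldehyde. The oxidation must spare the terminal alkene.

14 ⇒ 11 (key disconnection). The lactone bond O1–C2 is cut and C3 is reconnected to C6 as a cyclopropane. The 1,4-dicarbonyl pattern and the trans lactone then come from one strained precursor that already holds C4 and C5. Checked atom by atom, the carbinol carbon of 11 has the spatial arrangement of C5 in 23 (R), the cyclopropane carbon bearing it maps onto C4 of 14, and the formyl and allyl groups of 14 come out trans. The forward step needs cleavage of C3–C6 only, and lactonisation faster than any fragmentation of the β-hydroxy aldehyde.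

11 ⇒ 9 + 10. The C5–C1′ bond is cut. An aldehyde on a stereodefined cyclopropane and an allyl nucleophile are the simplest pieces. The addition must be Felkin–Anh selective under a Lewis acid that leaves the oxalate and the cyclopropane intact.

9 ⇒ 7 (through 8). The formyl carbon (future C5) and the oxalyl carbon are reconnected as an enol ether C=C. An aldehyde next to an acylated cyclopropanol is the ozonolysis product of a cyclopropane-fused dihydrofuran. The gain is a bicyclic, crystallisable compound whose enantiomeric purity can be raised before the oily intermediates. The forward step needs that alkene to be the only one.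

7 ⇒ 5 + 6. The two cyclopropane bonds to C3 (C3–C4 and C3–C6) are cut, giving a furan and a carbene carbon. Both are bulk chemicals and the three ring centres are set in one catalytic step. The cyclopropanation must be selective for the unsubstituted furan double bond, for the exo ester and for one furan face.

## Other disconnections considered

Alternative 1: The ring is opened at O1–C5 and the C4 carboxyl is exchanged for iodine, which leads back to the axially chiral allenoic acid A2 (axis C3=C4=C5, aR). In the forward sense iodine would activate the C4=C5 bond of A2 and the carboxyl oxygen would close on C5 from its own side of the allene, giving the iodobutenolide A1 with C5 R. A carbonylation of the C4–I bond (for example Pd(OAc)2/PPh3 under CO) and ester cleavage would finish the target.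
- In its favour: the C3=C4 alkene and the methyl group would be in place from the start, C4 would never be a stereocentre, and no alkene migration would be needed. On these structural points it is better than the chosen plan.
- Against it: A2 would have to be made as one enantiomer of an allene, which needs its own asymmetric sequence or a resolution. Axial information could leak through a reversible iodonium or allyl cation. The carbonylation would act on a hindered, electron-poor vinyl iodide in basic medium with the acidic C5–H already present.
- Comparison: after the key step this alternative would be about equal in step count (two or three steps against five). Before it, the chosen plan is shorter and draws its chirality from a catalytic step on a cheap furan. Both key steps are stereospecific relays, from an axis here and from a ring there.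

Alternative 2: The bonds C4–C6 (as C4–vinyl), C3–C2 and C2–O1 are cut, back to the propargylic alcohol A4, vinylmagnesium chloride and carbon dioxide. In the forward sense the magnesium alkoxide of A4 would direct anti addition of the vinyl group to C4 with magnesium on C3, carbon dioxide would carboxylate C3, and acidification would close the butenolide A3. Oxidative cleavage of the vinyl group to the C6 acid and oxidation of the chain terminus would follow.
- In its favour: three bonds and the ring would form in one flask. C5 would be set beforehand by a standard asymmetric alkynylation or ynone reduction and would sit as an alkoxide, not as an acidic butenolide C–H, during the basic step. The alkene would be born in its final position. In step economy and in safety for C5 it is better than the chosen plan.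
- Against it: carbomagnesiation of an internal methyl alkyne needs forcing conditions with a waxy long-chain substrate. The vinyl group would have to be cleaved selectively next to the butenolide alkene. Two separate oxidations to acids would be needed at the end.
- Comparison: mechanistically it relies on chelation control, the chosen plan on strain release. The chosen plan is longer but keeps every step on small, easily purified intermediates until the chain is attached.

Alternative 3: The C3=C4 bond is cut, back to the phosphonate A6, in which the C5 oxygen carries a 2-phosphonopropanoyl group and C4 is the ketone of an α-keto ester. In the forward sense the phosphonate carbanion at C3 would condense with the C4 ketone in an intramolecular Horner–Wadsworth–Emmons reaction, closing the ring and the tetrasubstituted alkene to give the diester A5. Acid would then remove both tert-butyl groups.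
- In its favour: ring and alkene in one mild step, full convergence, and only one deprotection after the key step. Its endgame is better than that of the chosen plan.
- Against it: in A6 the stereocentre C5 is α to a ketone and carries an acyloxy group, so the base needed for the olefination could enolise it or move the acyl group. An enantiopure α′-hydroxy α-keto ester would not be a simple building block.
- Comparison: on step count it would be equal or better. On stereochemical security it is weaker, because the chosen plan carries C5 as a carbinol or lactone ether carbon through non-enolising steps until the last one.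

Key step: step 6

Assumption: the (R,R)-configured isopropyl bis(oxazoline) ligand is taken to direct the carbene to the furan face that gives (1R,5R,6R)-7; if the induction runs the other way, the (S,S) ligand is used and nothing else in the route changes.

## Route

Step 1
Reactants: 1 11-bromoundecanoic acid; 2 allylmagnesium bromide
Product: 3 tetradec-13-enoic acid
Conditions: 2 (2.5 equiv), Li2CuCl4 (3 mol %), THF, −20 °C → rt; 1 M HCl
Reagents that add atoms: none
Why: Copper-catalysed sp3–sp3 Grignard cross-coupling (Kochi type) at the primary bromide; the first equivalent of 2 converts the acid into its magnesium carboxylate, which is inert to further Grignard addition under these conditions.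

Step 2
Reactants: 3 tetradec-13-enoic acid
Product: 4 benzyl tetradec-13-enoate
Conditions: BnBr, K2CO3, DMF, rt
Reagents that add atoms: benzyl bromide, BrCc1ccccc1
Why: SN2 O-alkylation of the potassium carboxylate; the benzyl ester keeps the metathesis partner neutral and falls off later in the hydrogenation of the chain.

Step 3
Reactants: 5 methyl furan-2-carboxylate (methyl 2-furoate); 6 ethyl diazoacetate
Product: 7 6-ethyl 3-methyl (1R,5R,6R)-2-oxabicyclo[3.1.0]hex-3-ene-3,6-dicarboxylate
Conditions: Cu(OTf)2 (1 mol %), (4R,4′R)-2,2′-(propane-2,2-diyl)bis(4-isopropyl-4,5-dihydrooxazole) (1.2 mol %), PhNHNH2 (1 mol %), CH2Cl2, 0 °C, slow addition of 6; recrystallisation (pentane)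
Reagents that add atoms: none
Why: Asymmetric copper-carbene cyclopropanation; phenylhydrazine reduces Cu(OTf)2 to the active monovalent copper complex, and the carbene adds to the unsubstituted, more electron-rich furan double bond remote from the ester. The carbene ester ends exo and the C2-symmetric ligand selects the furan face, which sets all three ring centres; recrystallisation should raise the enantiomeric purity at this crystalline stage.

Step 4
Reactants: 7 6-ethyl 3-methyl (1R,5R,6R)-2-oxabicyclo[3.1.0]hex-3-ene-3,6-dicarboxylate
Product: 9 (1R,2R,3R)-2-(ethoxycarbonyl)-3-formylcyclopropyl methyl oxalate, via secondary ozonide 8 (not isolated)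
Conditions: O3, CH2Cl2, −78 °C; Me2S, −78 °C → rt
Reagents that add atoms: ozone, [O-][O+]=O
Why: Ozonolysis of the only alkene, the enol ether; one alkene carbon becomes the formyl group and the other the oxalyl carbonyl on the former ring oxygen, and the cyclopropane centres are untouched. Compound 9 is used crude because the oxalate is hydrolytically labile.

Step 5
Reactants: 9 (1R,2R,3R)-2-(ethoxycarbonyl)-3-formylcyclopropyl methyl oxalate; 10 allyltrimethylsilane
Product: 11 (1R,2R,3S)-2-(ethoxycarbonyl)-3-[(1R)-1-hydroxybut-3-en-1-yl]cyclopropyl methyl oxalate
Conditions: BF3·OEt2 (1.1 equiv), CH2Cl2, −78 °C; aq. NaHCO3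
Reagents that add atoms: none
Why: Hosomi–Sakurai allylation through an open transition state; in the Felkin–Anh arrangement the ring bond to the oxalyloxy-bearing carbon stands perpendicular to the carbonyl and the allyl group enters anti to it, which should give the (R)-carbinol (future C5). Compound 11 is carried on without chromatography.

Step 6
Reactants: 11 (1R,2R,3S)-2-(ethoxycarbonyl)-3-[(1R)-1-hydroxybut-3-en-1-yl]cyclopropyl methyl oxalate
Product: 14 (2R,3S)-5-oxo-2-(prop-2-en-1-yl)oxolane-3-carbaldehyde, via cyclopropanol 12 (not isolated), via open-chain hydroxy aldehyde 13 (not isolated)
Conditions: Ba(OH)2·8H2O (0.55 equiv), MeOH, 0 °C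
Reagents that add atoms: none
Why: Hydroxide attacks the very electrophilic oxalyl ester first and frees cyclopropanol 12 as its alkoxide. The oxygen donor on C6 and the ester acceptor on C3 make C3–C6 a push–pull bond, which breaks in a retro-aldol sense so that C6 becomes the aldehyde and C3 an ester enolate that methanol protonates to give 13. Cleavage of C4–C6 instead would leave an unstabilised carbanion on C4, so the position of the ester fixes the regiochemistry. The C5 hydroxyl then attacks the ester carbonyl C2 (5-exo-trig), forms O1–C2, expels ethoxide and closes the γ-lactone ring O1–C2–C3–C4–C5. The closest known reaction type is the base-induced opening of 2-acyloxy- or 2-siloxycyclopropanecarboxylates to γ-oxo esters, joined to the lactonisation of a γ-hydroxy ester. No stereocentre is created: C4 keeps the configuration of the cyclopropane carbon and C5 that of the carbinol, which places formyl and allyl trans; trans is also the more stable arrangement, and C4 is erased in step 11 in any case. The selectivity needed is lactonisation ahead of retro-aldol cleavage of C4–C5 and ahead of β-elimination of the lactone carboxylate from the aldehyde enolate; the low temperature, the sub-stoichiometric hydroxide and the fast five-membered ring closure are relied on for this.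

Step 7
Reactants: 14 (2R,3S)-5-oxo-2-(prop-2-en-1-yl)oxolane-3-carbaldehyde
Product: 15 (2R,3S)-5-oxo-2-(prop-2-en-1-yl)oxolane-3-carboxylic acid
Conditions: NaClO2, NaH2PO4, 2-methylbut-2-ene, t-BuOH/H2O, 0 °C → rt
Reagents that add atoms: sodium chlorite, [Na+].[O-]Cl=O
Why: Pinnick oxidation under buffered, non-enolising conditions; 2-methylbut-2-ene traps the hypochlorous acid, so the terminal alkene and the centre α to the formyl group should be spared.

Step 8
Reactants: 15 (2R,3S)-5-oxo-2-(prop-2-en-1-yl)oxolane-3-carboxylic acid; 4 benzyl tetradec-13-enoate
Product: 16 (2R,3S)-2-[(2E)-15-(benzyloxy)-15-oxopentadec-2-en-1-yl]-5-oxooxolane-3-carboxylic acid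
Conditions: second-generation Grubbs catalyst RuCl2(=CHPh)(H2IMes)(PCy3) (3 mol %), 4 (3 equiv), CH2Cl2, 40 °C
Reagents that add atoms: none
Why: Olefin cross-metathesis between two unhindered terminal alkenes, driven by loss of ethene and by the excess of 4; the acidic cross product is separated from neutral 4 and its homodimer by base extraction. The alkene geometry (mainly E expected) is irrelevant because the bond is saturated next.

Step 9
Reactants: 16 (2R,3S)-2-[(2E)-15-(benzyloxy)-15-oxopentadec-2-en-1-yl]-5-oxooxolane-3-carboxylic acid
Product: 17 (2R,3S)-2-(14-carboxytetradecyl)-5-oxooxolane-3-carboxylic acid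
Conditions: H2 (1 atm), 10% Pd/C, EtOAc, rt
Reagents that add atoms: none
Why: Heterogeneous hydrogenation saturates C2′=C3′ and hydrogenolyses the benzyl ester in the same operation; the lactone and both stereocentres are inert.

Step 10
Reactants: 17 (2R,3S)-2-(14-carboxytetradecyl)-5-oxooxolane-3-carboxylic acid
Product: 20 (2R,3S)-2-(14-carboxytetradecyl)-4-methylidene-5-oxooxolane-3-carboxylic acid, via α-carboxy lactone 18 (not isolated), via Mannich base 19 (not isolated)
Conditions: MeOMgOCO2Me (2 M in DMF, excess), 130 °C; cold 10% HCl; then 37% aq. HCHO, PhNHMe, NaOAc, AcOH, rt
Reagents that add atoms: formaldehyde, C=O; methoxymagnesium methyl carbonate, COC(=O)O[Mg]OC, and N-methylaniline, CNc1ccccc1, add atoms to 18 and 19 only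
Why: α-Carboxylation of the lactone at C3 as a magnesium chelate, followed by Mannich aminomethylation and decarboxylative elimination of the amine; the two carboxyl groups are magnesium carboxylate spectators and C3 is the only activated position. Compound 18 is carried on crude after cold acidification because it decarboxylates on warming.

Step 11
Reactants: 20 (2R,3S)-2-(14-carboxytetradecyl)-4-methylidene-5-oxooxolane-3-carboxylic acid
Product: 23 (2R)-2-(14-carboxytetradecyl)-4-methyl-5-oxo-2,5-dihydrofuran-3-carboxylic acid, via exo-methylene bis(anhydride) 21 (not isolated), via butenolide bis(anhydride) 22 (not isolated)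
Conditions: Ac2O, 100 °C; then THF/H2O, 50 °C
Reagents that add atoms: acetic anhydride, CC(=O)OC(C)=O (acetyl groups of 21 and 22 only); water, O (hydrolysis of 22)
Why: Isomerisation of a β,γ-unsaturated acid derivative to its conjugated isomer: the mixed anhydride at C6 acidifies C4–H, enolisation and protonation at the exocyclic CH2 give the tetrasubstituted C3=C4 bond, which is the thermodynamic sink. Only acetate is present as base, so the C5–H bond should stay intact, and mild aqueous hydrolysis returns both acids.

## Compound list

1 | 11-bromoundecanoic acid | OC(=O)CCCCCCCCCCBr | starting material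
2 | allylmagnesium bromide | C=CC[Mg]Br | starting material
3 | tetradec-13-enoic acid | C=CCCCCCCCCCCCC(=O)O | intermediate
4 | benzyl tetradec-13-enoate | C=CCCCCCCCCCCCC(=O)OCc1ccccc1 | intermediate
5 | methyl furan-2-carboxylate (methyl 2-furoate) | COC(=O)c1ccco1 | starting material
6 | ethyl diazoacetate | CCOC(=O)C=[N+]=[N-] | starting material
7 | 6-ethyl 3-methyl (1R,5R,6R)-2-oxabicyclo[3.1.0]hex-3-ene-3,6-dicarboxylate | CCOC(=O)[C@@H]1[C@H]2C=C(C(=O)OC)O[C@@H]12 | intermediate
8 | secondary ozonide of 7 (1,2,4-trioxolane across the former enol ether carbons; the two new acetal centres not defined) | CCOC(=O)[C@@H]1[C@H]2C3OOC(C(=O)OC)(O3)O[C@@H]12 | intermediate (not isolated)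
9 | (1R,2R,3R)-2-(ethoxycarbonyl)-3-formylcyclopropyl methyl oxalate | CCOC(=O)[C@@H]1[C@@H](C=O)[C@H]1OC(=O)C(=O)OC | intermediate
10 | allyltrimethylsilane | C=CC[Si](C)(C)C | starting material
11 | (1R,2R,3S)-2-(ethoxycarbonyl)-3-[(1R)-1-hydroxybut-3-en-1-yl]cyclopropyl methyl oxalate | CCOC(=O)[C@@H]1[C@@H]([C@H](O)CC=C)[C@H]1OC(=O)C(=O)OC | intermediate
12 | ethyl (1R,2R,3S)-2-hydroxy-3-[(1R)-1-hydroxybut-3-en-1-yl]cyclopropane-1-carboxylate | CCOC(=O)[C@@H]1[C@@H]([C@H](O)CC=C)[C@H]1O | intermediate (not isolated)
13 | ethyl (3S,4R)-3-formyl-4-hydroxyhept-6-enoate | CCOC(=O)C[C@H](C=O)[C@H](O)CC=C | intermediate (not isolated)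
14 | (2R,3S)-5-oxo-2-(prop-2-en-1-yl)oxolane-3-carbaldehyde (trans) | O=C1C[C@H](C=O)[C@@H](CC=C)O1 | intermediate
15 | (2R,3S)-5-oxo-2-(prop-2-en-1-yl)oxolane-3-carboxylic acid | O=C1C[C@H](C(=O)O)[C@@H](CC=C)O1 | intermediate
16 | (2R,3S)-2-[(2E)-15-(benzyloxy)-15-oxopentadec-2-en-1-yl]-5-oxooxolane-3-carboxylic acid | O=C1C[C@H](C(=O)O)[C@@H](C/C=C/CCCCCCCCCCCC(=O)OCc2ccccc2)O1 | intermediate
17 | (2R,3S)-2-(14-carboxytetradecyl)-5-oxooxolane-3-carboxylic acid | O=C1C[C@H](C(=O)O)[C@@H](CCCCCCCCCCCCCCC(=O)O)O1 | intermediate
18 | (2R,3S)-2-(14-carboxytetradecyl)-5-oxooxolane-3,4-dicarboxylic acid (epimers at the new carboxyl-bearing carbon) | O=C1C(C(=O)O)[C@H](C(=O)O)[C@@H](CCCCCCCCCCCCCCC(=O)O)O1 | intermediate (not isolated)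
19 | (2R,3S)-2-(14-carboxytetradecyl)-4-{[methyl(phenyl)amino]methyl}-5-oxooxolane-3,4-dicarboxylic acid (quaternary centre not defined) | O=C1C(CN(C)c2ccccc2)(C(=O)O)[C@H](C(=O)O)[C@@H](CCCCCCCCCCCCCCC(=O)O)O1 | intermediate (not isolated)
20 | (2R,3S)-2-(14-carboxytetradecyl)-4-methylidene-5-oxooxolane-3-carboxylic acid | O=C1C(=C)[C@H](C(=O)O)[C@@H](CCCCCCCCCCCCCCC(=O)O)O1 | intermediate
21 | bis(acetic) mixed anhydride of 20 | O=C1C(=C)[C@H](C(=O)OC(C)=O)[C@@H](CCCCCCCCCCCCCCC(=O)OC(C)=O)O1 | intermediate (not isolated)
22 | bis(acetic) mixed anhydride of 23 | CC1=C(C(=O)OC(C)=O)[C@@H](CCCCCCCCCCCCCCC(=O)OC(C)=O)OC1=O | intermediate (not isolated)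
23 | (2R)-2-(14-carboxytetradecyl)-4-methyl-5-oxo-2,5-dihydrofuran-3-carboxylic acid | CC1=C(C(=O)O)[C@@H](CCCCCCCCCCCCCCC(=O)O)OC1=O | target

## Step count and least certain steps

Total step count: 11. Longest linear sequence: 9 steps (steps 3 to 11, from 5); the two-step branch (steps 1 and 2) joins in step 8.

**Step 6 (key step).** What may go wrong: the aldehyde enolate of 14 may expel the lactone carboxylate by β-elimination, 13 may fragment by retro-aldol cleavage of C4–C5, or lactonisation may lag and leave open-chain ester. All of these arise from having a free β-oxygenated aldehyde in base. The fallback changes the medium from base to acid and masks the aldehyde as it forms. It sets out from 11, which would be treated with HCl in methanol (from acetyl chloride, 0 °C to rt). The oxalate is transesterified off, the push–pull cyclopropanol opens under acid, the aldehyde is trapped as its dimethyl acetal and the hydroxy ester lactonises, which should give (4S,5R)-4-(dimethoxymethyl)-5-(prop-2-en-1-yl)oxolan-2-one F1. Hydrolysis of the acetal with aqueous trifluoroacetic acid would return to the route at 14.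

**Step 11.** What may go wrong: loss of configuration at C5 by deprotonation of the doubly activated allylic C5–H of 22 at 100 °C, incomplete migration of the alkene, or slow hydrolysis of oligomeric anhydrides of the chain acid. The fallback replaces enolisation by a metal hydride addition–elimination pathway, which needs no carbanion at C4 or C5. It sets out from 20, which would be heated with RhCl(PPh3)3 (5 mol %) and a few mol % of Et3SiH in toluene at 90 °C. Rhodium hydride adds across the exocyclic alkene and β-hydride elimination towards C4 gives the endocyclic isomer; aqueous work-up would return to the route at 23. No new compound lies on the way.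

**Step 10.** What may go wrong: incomplete carboxylation at C3 followed by decarboxylation back to 17 on work-up, or conjugate addition of N-methylaniline to the new methylene lactone. The fallback builds the methylene group by amine quaternisation and elimination. It sets out from 17, which would be converted into its trianion with LiN(SiMe3)2 (3.3 equiv, THF, −78 °C) and aminomethylated at C3 with dimethyl(methylidene)ammonium iodide to give (2R,3S,4R)-2-(14-carboxytetradecyl)-4-[(dimethylamino)methyl]-5-oxooxolane-3-carboxylic acid F2. Methyl iodide in methanol would give the trimethylammonium iodide of F2, F3, and aqueous NaHCO3 would eliminate trimethylamine and return to the route at 20.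

**Step 3.** What may go wrong: insufficient face selection by the ligand, carbene dimerisation competing with cyclopropanation, or an induction opposite to the assumed sense. The fallback replaces asymmetric catalysis by resolution. It sets out from 5 and 6, which would be combined with Rh2(OAc)4 (0.5 mol %, CH2Cl2, rt, slow addition) to give the racemate, that is 7 together with its mirror image 6-ethyl 3-methyl (1S,5S,6S)-2-oxabicyclo[3.1.0]hex-3-ene-3,6-dicarboxylate F4. Preparative chromatography on a cellulose tris(3,5-dimethylphenylcarbamate) phase would separate the two and return to the route at 7.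

**Step 5.** What may go wrong: poor facial selectivity in the open transition state, or Lewis-acid-induced loss of the oxalate and opening of the donor–acceptor cyclopropane. The fallback replaces substrate control under a Lewis acid by reagent control in a closed transition state without Lewis acid. It sets out from 9, which would be treated with the allylboronate of diisopropyl tartrate (the enantiomer that reinforces the Felkin–Anh sense, expected to be the one from (S,S)-tartrate) in toluene with 4 Å molecular sieves at −78 °C. Aqueous work-up would return to the route at 11. No new compound lies on the way.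

## Further compounds

F1 | step 6 | (4S,5R)-4-(dimethoxymethyl)-5-(prop-2-en-1-yl)oxolan-2-one | O=C1C[C@H](C(OC)OC)[C@@H](CC=C)O1
F0 | step 11 | none | none
F2 | step 10 | (2R,3S,4R)-2-(14-carboxytetradecyl)-4-[(dimethylamino)methyl]-5-oxooxolane-3-carboxylic acid | O=C1[C@@H](CN(C)C)[C@H](C(=O)O)[C@@H](CCCCCCCCCCCCCCC(=O)O)O1
F3 | step 10 | trimethylammonium iodide of F2 | O=C1[C@@H](C[N+](C)(C)C)[C@H](C(=O)O)[C@@H](CCCCCCCCCCCCCCC(=O)O)O1.[I-]
F4 | step 3 | 6-ethyl 3-methyl (1S,5S,6S)-2-oxabicyclo[3.1.0]hex-3-ene-3,6-dicarboxylate | CCOC(=O)[C@H]1[C@@H]2C=C(C(=O)OC)O[C@H]12
F0 | step 5 | none | none
A1 | alternative 1 | tert-butyl 15-[(2R)-3-iodo-4-methyl-5-oxo-2,5-dihydrofuran-2-yl]pentadecanoate | CC1=C(I)[C@@H](CCCCCCCCCCCCCCC(=O)OC(C)(C)C)OC1=O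
A2 | alternative 1 | (aR)-19-tert-butoxy-2-methyl-19-oxononadeca-2,3-dienoic acid | CC(C(=O)O)=[C@@]=C([H])CCCCCCCCCCCCCCC(=O)OC(C)(C)C
A3 | alternative 2 | (5R)-4-ethenyl-3-methyl-5-{15-[tri(propan-2-yl)silyloxy]pentadecyl}furan-2(5H)-one | CC1=C(C=C)[C@@H](CCCCCCCCCCCCCCCO[Si](C(C)C)(C(C)C)C(C)C)OC1=O
A4 | alternative 2 | (4R)-19-[tri(propan-2-yl)silyloxy]nonadec-2-yn-4-ol | CC#C[C@H](O)CCCCCCCCCCCCCCCO[Si](C(C)C)(C(C)C)C(C)C
A5 | alternative 3 | tert-butyl (2R)-2-(15-tert-butoxy-15-oxopentadecyl)-4-methyl-5-oxo-2,5-dihydrofuran-3-carboxylate | CC1=C(C(=O)OC(C)(C)C)[C@@H](CCCCCCCCCCCCCCC(=O)OC(C)(C)C)OC1=O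
A6 | alternative 3 | di-tert-butyl (3R)-3-{[2-(diethoxyphosphoryl)propanoyl]oxy}-2-oxooctadecanedioate (phosphonate carbon not defined) | CCOP(=O)(OCC)C(C)C(=O)O[C@H](CCCCCCCCCCCCCCC(=O)OC(C)(C)C)C(=O)C(=O)OC(C)(C)C
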